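**Retrosynthetic overview**
The veratrate is cut at the acyl–O bond. The C7 carbinol is traced back to the ketone of a 2-methylcyclohept-2-enone (C7=O, C8–CH3, C8=C9).
Feature on which the strategy rests: taking C8 out of the seven-membered ring leaves a cis-fused hydrindan-5-one. Its angular C5 hydroxyl is β to the C7 carbonyl and vicinal to the angular C1 methyl, which makes it the ketol of a proline-catalysed triketone aldol.
C8 and its methyl therefore enter last, by chloro(methyl)carbene addition to the C7=C9 silyl enol ether and cyclopropyl-to-allyl cleavage of the C7–C9 bond.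
The C4 isopropyl group enters earlier, by conjugate addition to a C3=C4 cyclopentenone on the face of the C5 oxygen, and the C2 carbonyl is then erased.
Ring order: five-membered ring purchased, six-membered ring by aldol, cyclopropane by [2+1] addition, seven-membered ring by enlargement of the six-membered ring.

Key step: step 15

Remark: daucane numbers of the target are used for all bicyclic compounds (C1 methyl-bearing fusion carbon, C2/C3 ring CH2, C4 isopropyl carbon, C5 oxygenated fusion carbon, C6 CH2, C7 ester carbon, C8=C9 alkene, C10 CH2); the hydrindanes lack C8, so C7 is bonded to C9, and "top face" means the face of the C1 methyl group.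

**Step 1**
Reactants: 1 2-methylcyclopentane-1,3-dione; 2 methyl vinyl ketone
Product: 3 2-methyl-2-(3-oxobutyl)cyclopentane-1,3-dione
Conditions: H2O, AcOH (cat.), 70 °C
Reagents that add atoms: none
Why: Michael addition of the acidic cyclic 1,3-dione to the enone stops at the mono-adduct because the attacked carbon becomes quaternary, and no stereocentre is formed.

**Step 2**
Reactants: 3 2-methyl-2-(3-oxobutyl)cyclopentane-1,3-dione
Product: 4 (3aR,7aR)-3a-hydroxy-7a-methylhexahydro-1H-indene-1,5(4H)-dione (cis ketol, C1–CH3 and C5–OH both on the top face)
Conditions: (R)-proline (3 mol %), DMF, 20 °C; crystallisation to raise enantiopurity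
Reagents that add atoms: none
Why: In this Hajos–Parrish–Eder–Sauer–Wiechert reaction the (R)-proline enamine of the side-chain ketone attacks one of the two enantiotopic ring carbonyls through a carboxylic-acid-organised transition state, which sets C1 and C5 together as the cis ketol (mirror image of the (S)-proline product), and the neutral medium at room temperature leaves the tertiary alcohol undehydrated.

**Step 3**
Reactants: 4 cis ketol
Product: 5 C5 trimethylsilyl ether of 4
Conditions: N-(trimethylsilyl)imidazole, CH2Cl2, 0 °C to rt
Reagents that add atoms: N-(trimethylsilyl)imidazole, C[Si](C)(C)n1ccnc1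
Why: Silyl transfer from the neutral but powerful N-silylimidazole caps the tertiary alcohol without enolising either ketone, so no free hydroxyl is present in the Lewis-acid step that follows.

**Step 4**
Reactants: 5 C5 trimethylsilyl ether of the ketol
Product: 6 C7 ethylene ketal of 5 (C2 ketone free)
Conditions: TMSOCH2CH2OTMS (1.1 equiv), TMSOTf (5 mol %), CH2Cl2, −78 °C; pyridine quench
Reagents that add atoms: 1,2-bis(trimethylsilyloxy)ethane, C[Si](C)(C)OCCO[Si](C)(C)C
Why: Noyori ketalisation under aprotic low-temperature conditions selects the open six-ring ketone over the C2 ketone, which is neopentyl next to quaternary C1, and avoids the protic acid and heat that would eliminate the β-oxygen at C5.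

**Step 5**
Reactants: 6 C7 ketal ketone
Product: 8 C2 trimethylsilyl enol ether of 6 (C2=C3; C5–OTMS kept), via C2 lithium enolate 7 (not isolated)
Conditions: LiN(iPr)2 (LDA), THF, −78 °C; then TMSCl, Et3N, −78 to 0 °C
Reagents that add atoms: chlorotrimethylsilane, C[Si](C)(C)Cl
Why: Kinetic deprotonation can occur only at C3 because C1 is quaternary, and O-silylation of the enolate gives a single silyl enol ether.

**Step 6**
Reactants: 8 C2 silyl enol ether
Product: 9 C5-siloxy cyclopentenone (C2=O, C3=C4, C7 ketal)
Conditions: Pd(OAc)2 (10 mol %), O2 (1 atm), DMSO, rt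
Reagents that add atoms: none
Why: In this Saegusa–Ito oxidation, run catalytically with O2 as terminal oxidant, divalent palladium takes up the enol ether as an oxo-π-allyl species and β-hydride loss from C4 gives the C3=C4 enone.

**Step 7**
Reactants: 9 C5-siloxy cyclopentenone
Product: 10 C5-hydroxy cyclopentenone (C7 ketal, C2=O, C3=C4)
Conditions: Bu4NF, AcOH (1:1), THF, 0 °C
Reagents that add atoms: none
Why: Buffered fluoride cleaves the Si–O bond under near-neutral conditions, which spares the ketal and avoids a free alkoxide that could start retro-aldol cleavage of the C1–C5 bond.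

**Step 8**
Reactants: 10 C5-hydroxy cyclopentenone; 11 isopropylmagnesium chloride
Product: 13 (4R)-C4-isopropyl ketone (isopropyl on the top face; C7 ketal; C5–OH free), via bis(chloromagnesium) alkoxide enolate 12 (not isolated)
Conditions: 11 (3.5 equiv), CuBr·SMe2 (30 mol %), THF, −78 to −30 °C; aq NH4Cl
Reagents that add atoms: none
Why: In this copper-catalysed conjugate addition of a Grignard reagent the first equivalent turns C5–OH into a small magnesium alkoxide that can guide the metal, and the organocopper species then attacks C4 on the convex face of the cis bicycle (the face of the C5 oxygen and C1 methyl, away from C6, C10 and the ketal), so the isopropyl group ends syn to the C5 oxygen.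

**Step 9**
Reactants: 13 C4-isopropyl ketone
Product: 14 C2 alcohol (2,5-diol, either C2 epimer or a mixture)
Conditions: NaBH4, MeOH, 0 °C to rt
Reagents that add atoms: none
Why: Borohydride reduces the only free ketone, and the new C2 centre needs no control because it is erased two steps later.

**Step 10**
Reactants: 14 C2 alcohol
Product: 15 C2 O-phenyl thionocarbonate (C5–OH free)
Conditions: PhOC(S)Cl, pyridine, DMAP (cat.), CH2Cl2, rt
Reagents that add atoms: O-phenyl chlorothionoformate, S=C(Cl)Oc1ccccc1
Why: Thioacylation for the Barton–McCombie sequence takes place only at the secondary C2 hydroxyl because the C5 hydroxyl is tertiary and walled in by C1 and C4, and a monofunctional aryl reagent avoids the cyclic thionocarbonate that a bis-electrophile could form with a cis 2,5-diol.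

**Step 11**
Reactants: 15 C2 O-phenyl thionocarbonate
Product: 16 C2-deoxy ketal alcohol
Conditions: Bu3SnH, AIBN (cat.), toluene, 100 °C
Reagents that add atoms: none
Why: In this Barton–McCombie deoxygenation the stannyl radical adds to sulfur, the C2–O bond fragments to a secondary radical, and hydrogen transfer gives the C2 methylene under neutral conditions that leave ketal and tertiary alcohol alone.

**Step 12**
Reactants: 16 C2-deoxy ketal alcohol
Product: 17 (3R,3aS,7aR)-3a-hydroxy-7a-methyl-3-(propan-2-yl)octahydro-5H-inden-5-one
Conditions: PPTS (cat.), acetone–H2O, 40 °C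
Reagents that add atoms: water, O
Why: Acid-catalysed ketal hydrolysis with a weak acid is enough for the dioxolane, whereas dehydration of ketols of this type calls for strong acid and heat.

**Step 13**
Reactants: 17 hydroxy hydrindanone
Product: 18 C5 trimethylsilyl ether of 17
Conditions: TMSOTf (1.2 equiv), 2,6-lutidine, CH2Cl2, −78 to −20 °C
Reagents that add atoms: trimethylsilyl trifluoromethanesulfonate, C[Si](C)(C)OS(=O)(=O)C(F)(F)F
Why: Silyl triflate with a hindered pyridine base silylates even this crowded tertiary alcohol at low temperature faster than it enolises the ketone, and this removes the alkoxide that could otherwise cleave C5–C6 by retro-aldol under the amide base of the next step.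

**Step 14**
Reactants: 18 C5-siloxy hydrindanone
Product: 20 bis-silyl compound (C5–OTMS; C7–OTMS enol ether; C7=C9), via C7 lithium enolate 19 (not isolated)
Conditions: LiN(iPr)2 (LDA), TMSCl (present from the start), THF, −78 °C; Et3N; cold NaHCO3/pentane work-up
Reagents that add atoms: chlorotrimethylsilane, C[Si](C)(C)Cl
Why: In this kinetic enolisation with in situ silyl trapping the bulky amide takes a proton from the open C9 methylene and not from C6, which is neopentyl next to the fully substituted siloxy-bearing C5, so the double bond is fixed between C7 and C9 and β-elimination of the C5 oxygen is avoided.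

**Step 15**
Reactants: 20 bis-silyl compound; 21 1,1-dichloroethane
Product: 23 5-(trimethylsilyloxy)dauc-8-en-7-one, via chloro(methyl)cyclopropane adduct 22 (not isolated)
Conditions: 21 (excess), n-BuLi (slow addition), Et2O, −40 °C to rt; NaHCO3 wash; then Et3N, toluene, 110 °C (Et2O distilled off, 22 not purified)
Reagents that add atoms: none
Why: n-BuLi deprotonates 21, and the 1,1-dichloroethyllithium loses LiCl as it hands chloro(methyl)carbene to the electron-rich C7=C9 bond of 20, forming C7–C8 and C8–C9 in one concerted [2+1] cycloaddition that closes the three-membered ring of 22. On heating, chloride leaves C8 while the C7–C9 bond opens in a two-electron disrotatory electrocyclic process pushed by the siloxy oxygen, and the resulting 1-siloxyallyl cation (the O-silylated enone) passes its silyl group to chloride, so the seven-membered ring arises by enlargement of the six-membered ring and not by end-to-end closure, with the C7 carbonyl, the C8 methyl and a ring-enforced cis C8=C9 alkene in place. The closest known reaction type is the halocarbene addition and cyclopropyl-to-allyl ring expansion of cyclic silyl enol ethers to 2-substituted cycloalk-2-enones. The three cyclopropane stereocentres of 22 are uncontrolled and need no control, since C7, C8 and C9 all end trigonal, and C1, C4 and C5 are untouched. What does matter is that chloride lies syn to the six-membered ring, the only orientation from which disrotation turns C6 and C10 inward as a seven-membered allyl cation requires, and the larger methyl group should prefer the outer position during the addition and so favour this epimer. Site selectivity rests on 20 having a single C=C bond, fixed between C7 and C9 in step 14, and Et3N keeps the released chlorosilane from generating acid that would strip the C5 silyl ether or dehydrate C5.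

**Step 16**
Reactants: 23 5-(trimethylsilyloxy)dauc-8-en-7-one
Product: 24 (1R,4R,5S)-5-hydroxydauc-8-en-7-one
Conditions: HF·pyridine, THF–pyridine, 0 °C
Reagents that add atoms: none
Why: Fluoride-driven cleavage of the tertiary silyl ether in a weakly acidic buffered medium avoids base, which would provoke retro-aldol cleavage or E1cB loss of the C5 oxygen from this β-hydroxy ketone.

**Step 17**
Reactants: 24 5-hydroxydauc-8-en-7-one
Product: 25 (1R,4R,5S,7R)-dauc-8-ene-5,7-diol (anti diol, C7–OH on the bottom face)
Conditions: Me4NBH(OAc)3, MeCN–AcOH, −20 °C
Reagents that add atoms: none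
Why: In this Evans–Saksena reduction the C5 hydroxyl displaces an acetate on boron and the bound hydride is delivered intramolecularly to the top face of the C7 carbonyl through a six-membered transition state, which places the new hydroxyl trans to C5–OH, and the reagent is too weak to reduce unbound carbonyls or to add 1,4, so the alkene stays.

**Step 18**
Reactants: 25 anti 5,7-diol; 26 3,4-dimethoxybenzoyl chloride
Product: 27 (3R,3aS,5R,8aR)-3a-hydroxy-6,8a-dimethyl-3-(propan-2-yl)-1,2,3,3a,4,5,8,8a-octahydroazulen-5-yl 3,4-dimethoxybenzoate (target)
Conditions: Et3N, DMAP (cat.), CH2Cl2, 0 °C to rt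
Reagents that add atoms: none
Why: DMAP-catalysed acylation with the acid chloride esterifies the secondary allylic C7 alcohol with retention at C7, and the crowded tertiary C5 alcohol is inert under these conditions.

**Compound list**
1 | 2-methylcyclopentane-1,3-dione | CC1C(=O)CCC1=O | starting material
2 | methyl vinyl ketone | CC(=O)C=C | starting material
3 | 2-methyl-2-(3-oxobutyl)cyclopentane-1,3-dione | CC(=O)CCC1(C)C(=O)CCC1=O | intermediate
4 | (3aR,7aR)-3a-hydroxy-7a-methylhexahydro-1H-indene-1,5(4H)-dione, cis ketol | O=C2C[C@]3(O)CCC(=O)[C@]3(C)CC2 | intermediate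
5 | C5 trimethylsilyl ether of 4 | O=C2C[C@]3(O[Si](C)(C)C)CCC(=O)[C@]3(C)CC2 | intermediate
6 | C7 ethylene ketal of 5 | O1CCOC12C[C@]3(O[Si](C)(C)C)CCC(=O)[C@]3(C)CC2 | intermediate
7 | C2 lithium enolate of 6 (C2=C3), not isolated | O1CCOC12C[C@]3(O[Si](C)(C)C)CC=C(O[Li])[C@]3(C)CC2 | intermediate
8 | C2 trimethylsilyl enol ether of 6 | O1CCOC12C[C@]3(O[Si](C)(C)C)CC=C(O[Si](C)(C)C)[C@]3(C)CC2 | intermediate
9 | C5-siloxy cyclopentenone, C7 ketal | O1CCOC12C[C@]3(O[Si](C)(C)C)C=CC(=O)[C@]3(C)CC2 | intermediate
10 | C5-hydroxy cyclopentenone, C7 ketal | O1CCOC12C[C@]3(O)C=CC(=O)[C@]3(C)CC2 | intermediate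
11 | isopropylmagnesium chloride | CC(C)[Mg]Cl | starting material
12 | bis(chloromagnesium) C5 alkoxide and C2 enolate of 13, not isolated | O1CCOC12C[C@]3(O[Mg]Cl)[C@@H](C(C)C)C=C(O[Mg]Cl)[C@]3(C)CC2 | intermediate
13 | (4R)-C4-isopropyl ketone, C7 ketal, isopropyl syn to C5–OH | O1CCOC12C[C@]3(O)[C@@H](C(C)C)CC(=O)[C@]3(C)CC2 | intermediate
14 | C2 alcohol (C2 configuration not fixed) | O1CCOC12C[C@]3(O)[C@@H](C(C)C)CC(O)[C@]3(C)CC2 | intermediate
15 | C2 O-phenyl thionocarbonate (C2 configuration not fixed) | O1CCOC12C[C@]3(O)[C@@H](C(C)C)CC(OC(=S)Oc4ccccc4)[C@]3(C)CC2 | intermediate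
16 | C2-deoxy ketal alcohol | O1CCOC12C[C@]3(O)[C@@H](C(C)C)CC[C@]3(C)CC2 | intermediate
17 | (3R,3aS,7aR)-3a-hydroxy-7a-methyl-3-(propan-2-yl)octahydro-5H-inden-5-one | O=C2C[C@]3(O)[C@@H](C(C)C)CC[C@]3(C)CC2 | intermediate
18 | C5 trimethylsilyl ether of 17 | O=C2C[C@]3(O[Si](C)(C)C)[C@@H](C(C)C)CC[C@]3(C)CC2 | intermediate
19 | C7 lithium enolate of 18 (C7=C9), not isolated | [Li]OC=2C[C@]3(O[Si](C)(C)C)[C@@H](C(C)C)CC[C@]3(C)CC=2 | intermediate
20 | bis-silyl compound: C5 silyl ether and C7=C9 silyl enol ether | C[Si](C)(C)OC=2C[C@]3(O[Si](C)(C)C)[C@@H](C(C)C)CC[C@]3(C)CC=2 | intermediate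
21 | 1,1-dichloroethane | CC(Cl)Cl | starting material
22 | chloro(methyl)cyclopropane adduct (C7, C8, C9 not fixed), not isolated | C[Si](C)(C)OC12C[C@]3(O[Si](C)(C)C)[C@@H](C(C)C)CC[C@]3(C)CC1C2(C)Cl | intermediate
23 | 5-(trimethylsilyloxy)dauc-8-en-7-one | O=C2C[C@]3(O[Si](C)(C)C)[C@@H](C(C)C)CC[C@]3(C)CC=C2C | intermediate
24 | (1R,4R,5S)-5-hydroxydauc-8-en-7-one | O=C2C[C@]3(O)[C@@H](C(C)C)CC[C@]3(C)CC=C2C | intermediate
25 | (1R,4R,5S,7R)-dauc-8-ene-5,7-diol, anti diol | O[C@@H]2C[C@]3(O)[C@@H](C(C)C)CC[C@]3(C)CC=C2C | intermediate
26 | 3,4-dimethoxybenzoyl chloride | COc1ccc(C(=O)Cl)cc1OC | starting material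
27 | (1R,4R,5S,7R)-5-hydroxydauc-8-en-7-yl 3,4-dimethoxybenzoate | COc1ccc(C(=O)O[C@@H]2C[C@]3(O)[C@@H](C(C)C)CC[C@]3(C)CC=C2C)cc1OC | target

Total step count: 18
Longest linear sequence: 18 steps (1 and 2 to 27)

**Steps most likely to fail**

1. Step 15. Carbene transfer to the enol ether may stay incomplete. The ring opening may also stall for the share of adduct that carries chloride anti to the six-membered ring, or that share may open toward C8 without ring enlargement.
 - The fallback sets out from 20 and moves the methyl group out of the carbene.
 - Dibromocarbene (CHBr3, KOtBu, pentane, −20 °C) should give the 8,8-dibromocyclopropane adduct F1. One bromide in it is necessarily syn to the ring, so the opening no longer depends on how the carbene was oriented.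
 - Gentle heating with Et3N in toluene should give the 8-bromo-5-(trimethylsilyloxy)cycloheptenone F2.
 - A Stille methylation under neutral conditions (Me4Sn, Pd2(dba)3, AsPh3, CuI, NMP) then installs the C8 methyl and comes back to the route at 23.

2. Step 8. Facial selectivity at C4 may be poor, and 1,2-addition or carbonyl reduction by the secondary Grignard reagent may compete.
 - The fallback sets out from 10 and replaces kinetic face control by thermodynamic control.
 - Reversible Michael addition of 2-nitropropane (DBU, MeCN, rt) should settle the bulky substituent on the less crowded convex face, syn to the C5 hydroxyl, as the 4-(2-nitropropan-2-yl) ketone F3.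
 - Radical denitration of the tertiary nitro group (Bu3SnH, AIBN, toluene, reflux) leaves the isopropyl group and comes back to the route at 13.

3. Step 17. Ligand exchange at the crowded tertiary C5 hydroxyl may be too slow, so that hydride delivery is undirected or does not occur.
 - The fallback sets out from 24 and uses an external hydride under Luche conditions (NaBH4, CeCl3·7H2O, MeOH, −78 °C), followed by separation of the C7 epimers.
 - The anti epimer is 25 and continues through step 18.
 - The syn 5,7-diol F4 is esterified with inversion at C7 by a Mitsunobu reaction (3,4-dimethoxybenzoic acid, PPh3, DIAD, toluene, 0 °C) and comes back to the route at 27, so both epimers converge on the target.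

**Further compounds**
F1 | step 15 | 8,8-dibromocyclopropane adduct of 20 (C7 and C9 not fixed) | C[Si](C)(C)OC12C[C@]3(O[Si](C)(C)C)[C@@H](C(C)C)CC[C@]3(C)CC1C2(Br)Br
F2 | step 15 | 8-bromo-5-(trimethylsilyloxy)cycloheptenone (8-bromo analogue of 23 lacking the C8 methyl) | O=C2C[C@]3(O[Si](C)(C)C)[C@@H](C(C)C)CC[C@]3(C)CC=C2Br
F3 | step 8 | 4-(2-nitropropan-2-yl) ketone, C7 ketal, substituent syn to C5–OH | O1CCOC12C[C@]3(O)[C@@H](C(C)(C)[N+](=O)[O-])CC(=O)[C@]3(C)CC2
F4 | step 17 | (1R,4R,5S,7S)-dauc-8-ene-5,7-diol, syn diol | O[C@H]2C[C@]3(O)[C@@H](C(C)C)CC[C@]3(C)CC=C2C
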